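**Retrosynthetic overview**
1. Target 20 comes from the 5,7-di-O-benzyl isoflavone 19 by hydrogenolysis. Ring C is the only ring built and it closes last, by acid-triggered attack of the unmasked 2'-OH on a dimethyl acetal (16 → 19).
2. Acetal 16 comes from chalcone 14 by an oxidative 1,2-shift of ring B (Tl(NO3)3, MeOH).
3. Chalcone 14 comes from the key C–C bond formation: a Claisen–Schmidt aldol condensation of the ring A acetophenone 11 with 3,4,5-trimethoxybenzaldehyde 12 (this bond becomes C2–C3).
4. Acetophenone 11 comes from phenol 6 (MOM ether, bromination, Br/Li exchange, Weinreb acylation). Phenol 6 comes from methyl 4-O-methylgallate 1 (benzylation, reduction, oxidation, Dakin-type oxidation).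
5. MOM on the ring-closing oxygen and benzyl on the other two fix the 6-methoxy (not 8-methoxy) regiochemistry. Rings A and B are bought.

Assumption: the target has no stereocentre (it is achiral), so no absolute configuration has to be set and the only stereo-element on the way is the E double bond of chalcone 14; methyl 3,5-dihydroxy-4-methoxybenzoate 1 is taken as a catalogue compound.

**Route**

Step 1
Reactants: 1 methyl 3,5-dihydroxy-4-methoxybenzoate
Product: 2 methyl 3,5-bis(benzyloxy)-4-methoxybenzoate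
Conditions: BnBr (2.4 equiv), K2CO3, DMF, 60 °C
Reagents that add atoms: benzyl bromide, BrCc1ccccc1
Why: Williamson ether synthesis; both phenoxides are O-benzylated while the ester and the aryl methyl ether are inert to K2CO3.

Step 2
Reactants: 2 methyl 3,5-bis(benzyloxy)-4-methoxybenzoate
Product: 3 [3,5-bis(benzyloxy)-4-methoxyphenyl]methanol
Conditions: LiAlH4, THF, 0 °C to rt; Fieser work-up
Reagents that add atoms: none
Why: Hydride reduction of the ester to the primary benzylic alcohol; the aryl ethers are untouched.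

Step 3
Reactants: 3 [3,5-bis(benzyloxy)-4-methoxyphenyl]methanol
Product: 4 3,5-bis(benzyloxy)-4-methoxybenzaldehyde
Conditions: activated MnO2 (excess), CH2Cl2, rt
Reagents that add atoms: none
Why: Chemoselective MnO2 oxidation of a benzylic alcohol stops at the aldehyde.

Step 4
Reactants: 4 3,5-bis(benzyloxy)-4-methoxybenzaldehyde
Product: 6 3,5-bis(benzyloxy)-4-methoxyphenol, via aryl formate 5 (not isolated)
Conditions: mCPBA (1.3 equiv), CH2Cl2, 0 °C to rt; aq. Na2S2O3/NaHCO3 wash; then K2CO3 (0.2 equiv), MeOH, N2, rt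
Reagents that add atoms: mCPBA, OOC(=O)c1cccc(Cl)c1
Why: Baeyer–Villiger (Dakin-type) oxidation; the electron-rich trialkoxyaryl group migrates in preference to hydride, and the formate is methanolysed only after the peracid is destroyed, which protects the oxidisable phenol.

Step 5
Reactants: 6 3,5-bis(benzyloxy)-4-methoxyphenol
Product: 7 1,3-bis(benzyloxy)-2-methoxy-5-(methoxymethoxy)benzene
Conditions: MOMCl (1.5 equiv), iPr2NEt (2 equiv), CH2Cl2, 0 °C to rt
Reagents that add atoms: chloromethyl methyl ether, COCCl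
Why: O-alkylation of the phenol gives a base-stable acetal protecting group that is later removed by acid without touching the benzyl ethers, so the ring-closing oxygen stays distinguishable.

Step 6
Reactants: 7 1,3-bis(benzyloxy)-2-methoxy-5-(methoxymethoxy)benzene
Product: 8 1,3-bis(benzyloxy)-4-bromo-2-methoxy-5-(methoxymethoxy)benzene
Conditions: NBS (1.05 equiv), MeCN, 0 °C, dark
Reagents that add atoms: N-bromosuccinimide, O=C1CCC(=O)N1Br
Why: Electrophilic aromatic bromination of a tetra-alkoxybenzene; the two free positions are equivalent by symmetry, so one equivalent of NBS gives a single monobromide.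

Step 7
Reactants: 8 1,3-bis(benzyloxy)-4-bromo-2-methoxy-5-(methoxymethoxy)benzene
Product: 11 1-[2,4-bis(benzyloxy)-3-methoxy-6-(methoxymethoxy)phenyl]ethan-1-one, via aryllithium 9 (not isolated), via lithium hemiaminal adduct 10 (not isolated)
Conditions: n-BuLi (1.1 equiv), THF, −78 °C, 20 min; MeC(O)N(OMe)Me (1.5 equiv), −78 to 0 °C; quench with water
Reagents that add atoms: N-methoxy-N-methylacetamide, CC(=O)N(C)OC
Why: Bromine–lithium exchange at −78 °C outruns benzylic deprotonation, and the Weinreb ketone synthesis stops at the ketone because the chelated tetrahedral adduct survives until the quench.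

Step 8
Reactants: 11 1-[2,4-bis(benzyloxy)-3-methoxy-6-(methoxymethoxy)phenyl]ethan-1-one; 12 3,4,5-trimethoxybenzaldehyde
Product: 14 (2E)-1-[2,4-bis(benzyloxy)-3-methoxy-6-(methoxymethoxy)phenyl]-3-(3,4,5-trimethoxyphenyl)prop-2-en-1-one, via aldol adduct 13 (not isolated)
Conditions: 12 (1.2 equiv), 50% aq. KOH, EtOH–THF, rt, 24–48 h
Reagents that add atoms: none
Why: Claisen–Schmidt (crossed aldol) condensation; the ketone enolate adds to the non-enolisable aldehyde and E1cB dehydration gives the conjugated chalcone as the thermodynamically favoured E isomer, with the protected 2'-oxygen excluding flavanone formation.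

Step 9
Reactants: 14 (2E)-1-[2,4-bis(benzyloxy)-3-methoxy-6-(methoxymethoxy)phenyl]-3-(3,4,5-trimethoxyphenyl)prop-2-en-1-one
Product: 16 1-[2,4-bis(benzyloxy)-3-methoxy-6-(methoxymethoxy)phenyl]-3,3-dimethoxy-2-(3,4,5-trimethoxyphenyl)propan-1-one (racemic), via organothallium adduct 15 (not isolated)
Conditions: Tl(NO3)3·3H2O (1.2 equiv), MeOH–HC(OMe)3 (3:1), rt
Reagents that add atoms: methanol, CO
Why: McKillop–Taylor oxidative rearrangement; methoxythallation of the enone by trivalent thallium is followed by loss of monovalent thallium with 1,2-migration of the electron-rich ring B to the α-carbon, and the oxocarbenium ion is trapped as the dimethyl acetal, while the masked 2'-oxygen blocks aurone formation.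

Step 10
Reactants: 16 1-[2,4-bis(benzyloxy)-3-methoxy-6-(methoxymethoxy)phenyl]-3,3-dimethoxy-2-(3,4,5-trimethoxyphenyl)propan-1-one
Product: 19 5,7-bis(benzyloxy)-6-methoxy-3-(3,4,5-trimethoxyphenyl)-4H-chromen-4-one, via free phenol acetal 17 (not isolated), via 2-methoxyisoflavanone 18 (not isolated)
Conditions: conc. HCl (10% v/v), MeOH–THF, 60 °C
Reagents that add atoms: none
Why: Acid-catalysed acetal exchange removes the MOM group only, the single free phenol cyclises onto the acetal-derived oxocarbenium ion and elimination of methanol aromatises ring C (cyclisation–elimination), so only the 6-methoxy regioisomer can form.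

Step 11
Reactants: 19 5,7-bis(benzyloxy)-6-methoxy-3-(3,4,5-trimethoxyphenyl)-4H-chromen-4-one
Product: 20 5,7-dihydroxy-6-methoxy-3-(3,4,5-trimethoxyphenyl)-4H-chromen-4-one
Conditions: H2 (1 atm), 10% Pd/C, EtOAc–MeOH, rt, stopped after uptake of 2 equiv
Reagents that add atoms: none
Why: Catalytic hydrogenolysis of the two benzyl ethers is faster than reduction of the chromone C2=C3 bond and leaves all four methyl ethers intact; the product is achiral.

**Compound list**
1 | methyl 3,5-dihydroxy-4-methoxybenzoate | COC(=O)c1cc(O)c(OC)c(O)c1 | starting material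
2 | methyl 3,5-bis(benzyloxy)-4-methoxybenzoate | COC(=O)c1cc(OCc2ccccc2)c(OC)c(OCc2ccccc2)c1 | intermediate
3 | [3,5-bis(benzyloxy)-4-methoxyphenyl]methanol | OCc1cc(OCc2ccccc2)c(OC)c(OCc2ccccc2)c1 | intermediate
4 | 3,5-bis(benzyloxy)-4-methoxybenzaldehyde | O=Cc1cc(OCc2ccccc2)c(OC)c(OCc2ccccc2)c1 | intermediate
5 | 3,5-bis(benzyloxy)-4-methoxyphenyl formate (formed in the flask) | O=COc1cc(OCc2ccccc2)c(OC)c(OCc2ccccc2)c1 | intermediate
6 | 3,5-bis(benzyloxy)-4-methoxyphenol | Oc1cc(OCc2ccccc2)c(OC)c(OCc2ccccc2)c1 | intermediate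
7 | 1,3-bis(benzyloxy)-2-methoxy-5-(methoxymethoxy)benzene | COCOc1cc(OCc2ccccc2)c(OC)c(OCc2ccccc2)c1 | intermediate
8 | 1,3-bis(benzyloxy)-4-bromo-2-methoxy-5-(methoxymethoxy)benzene | COCOc1cc(OCc2ccccc2)c(OC)c(OCc2ccccc2)c1Br | intermediate
9 | [2,4-bis(benzyloxy)-3-methoxy-6-(methoxymethoxy)phenyl]lithium (formed in the flask) | [Li]c1c(OCOC)cc(OCc2ccccc2)c(OC)c1OCc1ccccc1 | intermediate
10 | lithium 1-[2,4-bis(benzyloxy)-3-methoxy-6-(methoxymethoxy)phenyl]-1-[methoxy(methyl)amino]ethan-1-olate (racemic, formed in the flask) | CC(O[Li])(N(C)OC)c1c(OCOC)cc(OCc2ccccc2)c(OC)c1OCc1ccccc1 | intermediate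
11 | 1-[2,4-bis(benzyloxy)-3-methoxy-6-(methoxymethoxy)phenyl]ethan-1-one | CC(=O)c1c(OCOC)cc(OCc2ccccc2)c(OC)c1OCc1ccccc1 | intermediate
12 | 3,4,5-trimethoxybenzaldehyde | COc1cc(C=O)cc(OC)c1OC | starting material
13 | 1-[2,4-bis(benzyloxy)-3-methoxy-6-(methoxymethoxy)phenyl]-3-hydroxy-3-(3,4,5-trimethoxyphenyl)propan-1-one (racemic, formed in the flask) | COCOc1cc(OCc2ccccc2)c(OC)c(OCc2ccccc2)c1C(=O)CC(O)c1cc(OC)c(OC)c(OC)c1 | intermediate
14 | (2E)-1-[2,4-bis(benzyloxy)-3-methoxy-6-(methoxymethoxy)phenyl]-3-(3,4,5-trimethoxyphenyl)prop-2-en-1-one | COCOc1cc(OCc2ccccc2)c(OC)c(OCc2ccccc2)c1C(=O)/C=C/c1cc(OC)c(OC)c(OC)c1 | intermediate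
15 | 1-[2,4-bis(benzyloxy)-3-methoxy-6-(methoxymethoxy)phenyl]-2-(dinitratothallio)-3-methoxy-3-(3,4,5-trimethoxyphenyl)propan-1-one (racemic, relative configuration not controlled, formed in the flask) | COCOc1cc(OCc2ccccc2)c(OC)c(OCc2ccccc2)c1C(=O)C([Tl](O[N+](=O)[O-])O[N+](=O)[O-])C(OC)c1cc(OC)c(OC)c(OC)c1 | intermediate
16 | 1-[2,4-bis(benzyloxy)-3-methoxy-6-(methoxymethoxy)phenyl]-3,3-dimethoxy-2-(3,4,5-trimethoxyphenyl)propan-1-one (racemic) | COCOc1cc(OCc2ccccc2)c(OC)c(OCc2ccccc2)c1C(=O)C(C(OC)OC)c1cc(OC)c(OC)c(OC)c1 | intermediate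
17 | 1-[2,4-bis(benzyloxy)-6-hydroxy-3-methoxyphenyl]-3,3-dimethoxy-2-(3,4,5-trimethoxyphenyl)propan-1-one (racemic, formed in the flask) | Oc1cc(OCc2ccccc2)c(OC)c(OCc2ccccc2)c1C(=O)C(C(OC)OC)c1cc(OC)c(OC)c(OC)c1 | intermediate
18 | 5,7-bis(benzyloxy)-2,6-dimethoxy-3-(3,4,5-trimethoxyphenyl)-2,3-dihydro-4H-chromen-4-one (racemic diastereomer mixture, formed in the flask) | COC1Oc2cc(OCc3ccccc3)c(OC)c(OCc3ccccc3)c2C(=O)C1c1cc(OC)c(OC)c(OC)c1 | intermediate
19 | 5,7-bis(benzyloxy)-6-methoxy-3-(3,4,5-trimethoxyphenyl)-4H-chromen-4-one | COc1cc(-c2coc3cc(OCc4ccccc4)c(OC)c(OCc4ccccc4)c3c2=O)cc(OC)c1OC | intermediate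
20 | 5,7-dihydroxy-6-methoxy-3-(3,4,5-trimethoxyphenyl)-4H-chromen-4-one (achiral) | COc1cc(-c2coc3cc(O)c(OC)c(O)c3c2=O)cc(OC)c1OC | target

**Step count**
Total steps: 11. Longest linear sequence: 11 steps (1 → 20); aldehyde 12 is bought.

**Steps most likely to fail, and fallbacks**

Step 9 (oxidative rearrangement). The generated HNO3 may remove the MOM group early and divert the free 2'-hydroxychalcone to an aurone, or the thallium salt may attack the very electron-rich ring A. The fallback sets out from chalcone 14. Weitz–Scheffer epoxidation (30% H2O2, NaOH, MeOH–THF, 0 °C) gives the racemic trans-epoxide [2,4-bis(benzyloxy)-3-methoxy-6-(methoxymethoxy)phenyl][3-(3,4,5-trimethoxyphenyl)oxiran-2-yl]methanone F1. BF3·OEt2 in CH2Cl2 at 0 °C opens F1 at the benzylic carbon and a 1,2-aroyl shift (the classical chalcone epoxide rearrangement) gives the keto aldehyde 3-[2,4-bis(benzyloxy)-3-methoxy-6-(methoxymethoxy)phenyl]-3-oxo-2-(3,4,5-trimethoxyphenyl)propanal F2. Treating F2 with HCl in MeOH as in step 10 removes the MOM group and closes ring C, so the route is rejoined at isoflavone 19. Any MOM loss caused by BF3 only brings this cyclisation forward.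

Step 7 (Br/Li exchange and acylation). The crowded aryllithium may deprotonate the Weinreb amide or attack a neighbouring benzylic CH2. The fallback sets out from bromide 8. A Stille coupling with tributyl(1-ethoxyvinyl)stannane (Pd(PPh3)4, toluene, 110 °C) gives the enol ether 1,3-bis(benzyloxy)-4-(1-ethoxyethenyl)-2-methoxy-5-(methoxymethoxy)benzene F3. Its very acid-labile enol ether is hydrolysed under conditions that spare the MOM group (PPTS, wet acetone, rt), and the route is rejoined at acetophenone 11.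

Step 8 (Claisen–Schmidt condensation). The di-ortho-substituted ketone may condense slowly under equilibrating hydroxide conditions. The fallback sets out from acetophenone 11 and aldehyde 12. The kinetic lithium enolate of 11 (LDA, THF, −78 °C) is added to 12 and the aldol 13 is isolated this time. MsCl and Et3N in CH2Cl2 at 0 °C convert it into the mesylate 3-[2,4-bis(benzyloxy)-3-methoxy-6-(methoxymethoxy)phenyl]-3-oxo-1-(3,4,5-trimethoxyphenyl)propyl methanesulfonate F4. DBU then eliminates F4 to the E-enone, and the route is rejoined at chalcone 14.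

**Further compounds**
F1 | step 9 | [2,4-bis(benzyloxy)-3-methoxy-6-(methoxymethoxy)phenyl][3-(3,4,5-trimethoxyphenyl)oxiran-2-yl]methanone (racemic trans-epoxide, one enantiomer drawn) | COCOc1cc(OCc2ccccc2)c(OC)c(OCc2ccccc2)c1C(=O)[C@H]1O[C@@H]1c1cc(OC)c(OC)c(OC)c1
F2 | step 9 | 3-[2,4-bis(benzyloxy)-3-methoxy-6-(methoxymethoxy)phenyl]-3-oxo-2-(3,4,5-trimethoxyphenyl)propanal (racemic) | COCOc1cc(OCc2ccccc2)c(OC)c(OCc2ccccc2)c1C(=O)C(C=O)c1cc(OC)c(OC)c(OC)c1
F3 | step 7 | 1,3-bis(benzyloxy)-4-(1-ethoxyethenyl)-2-methoxy-5-(methoxymethoxy)benzene | CCOC(=C)c1c(OCOC)cc(OCc2ccccc2)c(OC)c1OCc1ccccc1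
F4 | step 8 | 3-[2,4-bis(benzyloxy)-3-methoxy-6-(methoxymethoxy)phenyl]-3-oxo-1-(3,4,5-trimethoxyphenyl)propyl methanesulfonate (racemic) | COCOc1cc(OCc2ccccc2)c(OC)c(OCc2ccccc2)c1C(=O)CC(OS(C)(=O)=O)c1cc(OC)c(OC)c(OC)c1
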